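**Plan**

Numbering (germacrane): carbocycle C1–C10; lactone ring O–C6–C7–C11–C12(=O); C13 is the exo-methylene carbon on C11, C14 the methyl on C10, C15 the hydroxymethyl on C4.
Cuts, in retrosynthetic order: C15 O–PMB; the C1/C10 epoxide oxygen and the C11=C13 olefin (back to a C13 dimethylamine); the C8 ester; C5–C6 (opens the ten-membered ring); C3–C4; C11–C13; C7–C8; C8–C9.
Enabling feature: C6 is the oxygen-bearing carbon of the butyrolactone ring and C5 is β to the C3 ketone. A carboxyl group on C6 can therefore be turned into a nucleophilic α-oxy radical that adds to C5 of a seco C4=C5 enone and closes the carbocycle C1–C10 onto the preformed lactone.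
Forward: C9–C3 chain with the E olefin → C8 dithiane → conjugate addition to the (S)-butenolide (C7–C8, lactone ring present from here on) → C8 carbinol → C13 aminomethyl → C4/C5/C15 vinyl unit on C3 → C6 acid and redox-active ester → ten-membered ring → angelate, epoxide and methylene lactone, free C15–OH.
Stereochemistry: C7 from the butenolide stereocentre (anti 1,4-addition); C8 by oxazaborolidine reduction matched with Felkin–Anh control; C6 re-formed trans to C7 in the radical closure; C4 by enolate protonation and equilibration; C1/C10 by outer-face peracid attack on the E olefin; E-1(10) from SeO2 oxidation; Z-angelate from angelic acid.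

Key step: step 18

Abbreviations: TBS = tert-butyldimethylsilyl; TBDPS = tert-butyldiphenylsilyl; PMB = 4-methoxybenzyl; Ang = angeloyl, (Z)-2-methylbut-2-enoyl; locants C1–C15 in the Why lines are germacrane locants.
Remark: C4 is enolisable next to the C3 ketone; the natural 4S configuration is assumed to be the thermodynamically preferred one in the ten-membered ring.
Remark: 22 and 23 are carried as both epimers at the C3 carbinol (germacrane numbering); C11 of the amine adducts is drawn as formed by anti alkylation (11R) and is erased in step 21.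

**Route**

Step 1
Reactants: 1 4-methylpent-3-en-1-ol
Product: 2 tert-butyldimethyl(4-methylpent-3-enyloxy)silane
Conditions: TBSCl, imidazole, CH2Cl2, 0 °C to rt
Reagents that add atoms: tert-butyldimethylsilyl chloride, CC(C)(C)[Si](C)(C)Cl
Why: Silyl ether formation at a primary alcohol is routine and gives a C3 oxygen group that is stable to the organolithium steps that follow.

Step 2
Reactants: 2 tert-butyldimethyl(4-methylpent-3-enyloxy)silane
Product: 3 (E)-5-(TBSO)-2-methylpent-2-en-1-ol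
Conditions: SeO2 (0.3 equiv), t-BuOOH (3 equiv), salicylic acid (0.1 equiv), CH2Cl2, rt
Reagents that add atoms: tert-butyl hydroperoxide, CC(C)(C)OO
Why: SeO2-catalysed allylic hydroxylation (ene reaction then [2,3]-sigmatropic shift) of a trisubstituted olefin attacks the E-methyl group at the more substituted end and so fixes the E geometry of the future C1=C10 bond.

Step 3
Reactants: 3 (E)-5-(TBSO)-2-methylpent-2-en-1-ol
Product: 4 (E)-1-bromo-5-(TBSO)-2-methylpent-2-ene
Conditions: CBr4, PPh3, CH2Cl2, 0 °C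
Reagents that add atoms: carbon tetrabromide, BrC(Br)(Br)Br
Why: The Appel reaction should turn the primary allylic alcohol into the bromide under neutral conditions without allylic transposition or loss of the silyl ether.

Step 4
Reactants: 5 1,3-dithiane; 4 (E)-1-bromo-5-(TBSO)-2-methylpent-2-ene
Product: 7 2-[(E)-5-(TBSO)-2-methylpent-2-enyl]-1,3-dithiane, via 2-lithio-1,3-dithiane 6 (not isolated)
Conditions: n-BuLi, THF, −30 °C; then 4, −78 to 0 °C
Reagents that add atoms: none
Why: Corey–Seebach alkylation, in which the soft dithianyl anion displaces the primary allylic bromide by SN2 attack at C9, should install C8 as a masked acyl anion.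

Step 5
Reactants: 8 (S)-5-(hydroxymethyl)furan-2(5H)-one
Product: 9 (S)-5-(TBDPSOCH2)furan-2(5H)-one
Conditions: TBDPSCl, imidazole, CH2Cl2, 0 °C to rt
Reagents that add atoms: tert-butyldiphenylsilyl chloride, CC(C)(C)[Si](Cl)(c1ccccc1)c1ccccc1
Why: Silylation of the primary alcohol gives the bulky C6 substituent that later shields one face of the butenolide.

Step 6
Reactants: 7 2-[(E)-5-(TBSO)-2-methylpent-2-enyl]-1,3-dithiane; 9 (S)-5-(TBDPSOCH2)furan-2(5H)-one
Product: 12 (4S,5S)-5-(TBDPSOCH2)-4-{2-[(E)-5-(TBSO)-2-methylpent-2-enyl]-1,3-dithian-2-yl}dihydrofuran-2(3H)-one, via lithiated dithiane 10 (not isolated), via lithium lactone enolate 11 (not isolated)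
Conditions: n-BuLi, THF, −20 °C; HMPA, −78 °C; then 9, −78 °C; AcOH quench at −78 °C
Reagents that add atoms: none
Why: Conjugate addition of a 2-lithio-1,3-dithiane to a butenolide (favoured over 1,2-addition by HMPA) should occur anti to the silyloxymethyl group on C6, which sets C7 and the 6,7-trans relationship.

Step 7
Reactants: 12 (4S,5S)-5-(TBDPSOCH2)-4-{2-[(E)-5-(TBSO)-2-methylpent-2-enyl]-1,3-dithian-2-yl}dihydrofuran-2(3H)-one
Product: 13 (4S,5S)-5-(TBDPSOCH2)-4-[(E)-6-(TBSO)-3-methylhex-3-enoyl]dihydrofuran-2(3H)-one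
Conditions: MeI, CaCO3, MeCN/H2O (9:1), 40 °C
Reagents that add atoms: water, O
Why: Alkylative dithiane hydrolysis (S-methylation, then water) under CaCO3 buffering should unmask the C8 ketone without base that could conjugate the 1(10) olefin or expel the lactone oxygen from C6, and it is placed before any amine is present.

Step 8
Reactants: 13 (4S,5S)-5-(TBDPSOCH2)-4-[(E)-6-(TBSO)-3-methylhex-3-enoyl]dihydrofuran-2(3H)-one
Product: 14 (4R,5S)-5-(TBDPSOCH2)-4-[(1R,3E)-6-(TBSO)-1-hydroxy-3-methylhex-3-enyl]dihydrofuran-2(3H)-one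
Conditions: (S)-1-methyl-3,3-diphenyltetrahydro-1H,3H-pyrrolo[1,2-c][1,3,2]oxazaborole (0.2 equiv), catecholborane, toluene, −78 °C; pH 7 buffer work-up
Reagents that add atoms: none
Why: Corey–Bakshi–Shibata reduction, in which the (S)-oxazaborolidine delivers hydride to the face that gives the 8R carbinol (the branched C7 acting as the large group), agrees with the Felkin–Anh preference of the C7 stereocentre and leaves the lactone untouched.

Step 9
Reactants: 14 (4R,5S)-5-(TBDPSOCH2)-4-[(1R,3E)-6-(TBSO)-1-hydroxy-3-methylhex-3-enyl]dihydrofuran-2(3H)-one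
Product: 15 (4S,5S)-4-[(1R,3E)-1,6-bis(TBSO)-3-methylhex-3-enyl]-5-(TBDPSOCH2)dihydrofuran-2(3H)-one
Conditions: TBSOTf, 2,6-lutidine, CH2Cl2, −78 to 0 °C
Reagents that add atoms: tert-butyldimethylsilyl trifluoromethanesulfonate, CC(C)(C)[Si](C)(C)OS(=O)(=O)C(F)(F)F
Why: Silyl triflate silylation of the hindered secondary alcohol is fast at low temperature and blocks the 8-hydroxyl before it can translactonise onto C12.

Step 10
Reactants: 15 (4S,5S)-4-[(1R,3E)-1,6-bis(TBSO)-3-methylhex-3-enyl]-5-(TBDPSOCH2)dihydrofuran-2(3H)-one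
Product: 17 (3R,4S,5S)-4-[(1R,3E)-1,6-bis(TBSO)-3-methylhex-3-enyl]-5-(TBDPSOCH2)-3-(Me2NCH2)dihydrofuran-2(3H)-one, via lithium lactone enolate 16 (not isolated)
Conditions: LiN(i-Pr)2, THF, −78 °C; then [CH2=NMe2]I, −78 to 0 °C
Reagents that add atoms: N,N-dimethylmethyleneiminium iodide (Eschenmoser's salt), C=[N+](C)C.[I-]
Why: Mannich reaction of the lithium lactone enolate with Eschenmoser's salt should bring in C13 as a dimethylaminomethyl group anti to the C7 branch (11R, a centre erased later) and keeps the future methylene lactone inert to radicals and nucleophiles.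

Step 11
Reactants: 17 (3R,4S,5S)-4-[(1R,3E)-1,6-bis(TBSO)-3-methylhex-3-enyl]-5-(TBDPSOCH2)-3-(Me2NCH2)dihydrofuran-2(3H)-one
Product: 18 (3R,4S,5S)-4-[(1R,3E)-1-(TBSO)-6-hydroxy-3-methylhex-3-enyl]-5-(TBDPSOCH2)-3-(Me2NCH2)dihydrofuran-2(3H)-one
Conditions: HF·pyridine, pyridine, THF, 0 °C
Reagents that add atoms: none
Why: Buffered HF·pyridine should cleave the unhindered primary TBS ether selectively while the hindered secondary TBS ether and the acid-stable TBDPS ether remain (selective desilylation).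

Step 12
Reactants: 18 (3R,4S,5S)-4-[(1R,3E)-1-(TBSO)-6-hydroxy-3-methylhex-3-enyl]-5-(TBDPSOCH2)-3-(Me2NCH2)dihydrofuran-2(3H)-one
Product: 19 (3R,4S,5S)-4-[(1R,3E)-1-(TBSO)-3-methyl-6-oxohex-3-enyl]-5-(TBDPSOCH2)-3-(Me2NCH2)dihydrofuran-2(3H)-one
Conditions: Dess–Martin periodinane, CH2Cl2, 0 °C to rt
Reagents that add atoms: none
Why: Dess–Martin oxidation should give the β,γ-unsaturated aldehyde under non-basic conditions that do not move the olefin into conjugation.

Step 13
Reactants: 20 2-bromoprop-2-en-1-ol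
Product: 21 1-[(2-bromoprop-2-enyloxy)methyl]-4-methoxybenzene
Conditions: NaH, THF/DMF, 0 °C; PMBCl, n-Bu4NI (cat.), rt
Reagents that add atoms: 4-methoxybenzyl chloride, COc1ccc(CCl)cc1
Why: Williamson etherification protects the C15 oxygen as a PMB ether that is stable to every step up to the final oxidative removal.

Step 14
Reactants: 19 (3R,4S,5S)-4-[(1R,3E)-1-(TBSO)-3-methyl-6-oxohex-3-enyl]-5-(TBDPSOCH2)-3-(Me2NCH2)dihydrofuran-2(3H)-one; 21 1-[(2-bromoprop-2-enyloxy)methyl]-4-methoxybenzene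
Product: 22 (3R,4S,5S)-4-[(1R,3E)-1-(TBSO)-6-hydroxy-3-methyl-7-(PMBOCH2)octa-3,7-dienyl]-5-(TBDPSOCH2)-3-(Me2NCH2)dihydrofuran-2(3H)-one (both carbinol epimers)
Conditions: CrCl2 (5 equiv), NiCl2 (2 mol %), DMF, rt
Reagents that add atoms: none
Why: Nozaki–Hiyama–Kishi coupling should add the alkenylchromium reagent chemoselectively to the aldehyde in the presence of the lactone and the amine and without enolising the aldehyde, forming C3–C4 and giving both C3 carbinol epimers, which converge on oxidation.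

Step 15
Reactants: 22 (3R,4S,5S)-4-[(1R,3E)-1-(TBSO)-6-hydroxy-3-methyl-7-(PMBOCH2)octa-3,7-dienyl]-5-(TBDPSOCH2)-3-(Me2NCH2)dihydrofuran-2(3H)-one (both carbinol epimers)
Product: 23 (3R,4S,5S)-4-[(1R,3E)-1-(TBSO)-6-hydroxy-3-methyl-7-(PMBOCH2)octa-3,7-dienyl]-5-(hydroxymethyl)-3-(Me2NCH2)dihydrofuran-2(3H)-one (both carbinol epimers)
Conditions: n-Bu4NF, AcOH, H2O, THF, rt
Reagents that add atoms: none
Why: Fluoride buffered with acetic acid should remove the primary TBDPS ether faster than the hindered secondary TBS ether (selective desilylation), freeing the hydroxymethyl group on C6.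

Step 16
Reactants: 23 (3R,4S,5S)-4-[(1R,3E)-1-(TBSO)-6-hydroxy-3-methyl-7-(PMBOCH2)octa-3,7-dienyl]-5-(hydroxymethyl)-3-(Me2NCH2)dihydrofuran-2(3H)-one (both carbinol epimers)
Product: 25 (2S,3S,4R)-3-[(1R,3E)-1-(TBSO)-3-methyl-6-oxo-7-(PMBOCH2)octa-3,7-dienyl]-4-(Me2NCH2)-5-oxotetrahydrofuran-2-carboxylic acid, via keto aldehyde 24 (not isolated)
Conditions: Dess–Martin periodinane (3 equiv), CH2Cl2, rt; filter, concentrate; then NaClO2, NaH2PO4, 2-methylbut-2-ene, t-BuOH/H2O, 0 °C to rt
Reagents that add atoms: sodium chlorite, [Na+].[O-]Cl=O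
Why: Dess–Martin oxidation of both alcohols followed by Pinnick oxidation of the aldehyde should give the enone and the C6 carboxylic acid, with 2-methylbut-2-ene guarding the olefins and the acidic buffer protecting the amine as its salt.

Step 17
Reactants: 25 (2S,3S,4R)-3-[(1R,3E)-1-(TBSO)-3-methyl-6-oxo-7-(PMBOCH2)octa-3,7-dienyl]-4-(Me2NCH2)-5-oxotetrahydrofuran-2-carboxylic acid
Product: 26 1,3-dioxoisoindolin-2-yl (2S,3S,4R)-3-[(1R,3E)-1-(TBSO)-3-methyl-6-oxo-7-(PMBOCH2)octa-3,7-dienyl]-4-(Me2NCH2)-5-oxotetrahydrofuran-2-carboxylate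
Conditions: N-hydroxyphthalimide, N,N'-diisopropylcarbodiimide, CH2Cl2, 0 °C to rt
Reagents that add atoms: N-hydroxyphthalimide, ON1C(=O)c2ccccc2C1=O
Why: Carbodiimide (Steglich-type) esterification with N-hydroxyphthalimide should turn the acid into the redox-active ester under neutral conditions.

Step 18
Reactants: 26 1,3-dioxoisoindolin-2-yl (2S,3S,4R)-3-[(1R,3E)-1-(TBSO)-3-methyl-6-oxo-7-(PMBOCH2)octa-3,7-dienyl]-4-(Me2NCH2)-5-oxotetrahydrofuran-2-carboxylate
Product: 27 (4S,6R,7S,8R,11R)-8-(TBSO)-13-(dimethylamino)-15-(PMBO)-3-oxogermacr-1(10)E-en-6,12-olide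
Conditions: undivided cell, reticulated vitreous carbon cathode, Mg anode, Mg(ClO4)2 (0.1 M), (CF3)2CHOH (10 equiv), MeCN, constant current (about 2.2 F/mol), 26 added by syringe pump to a final 2 mM, rt
Reagents that add atoms: none
Why: Proposed new method: the cathode transfers one electron to the N-acyloxyphthalimide of 26, which fragments to phthalimide anion, CO2 and the C6 lactone radical; this nucleophilic α-acyloxy radical adds to the unsubstituted terminus C5 of the 2-(alkoxymethyl) enone, which Mg(ClO4)2 activates by chelation between the C3 carbonyl and the C15 ether oxygen, and the resulting C4 α-keto radical is reduced to the magnesium enolate and protonated by (CF3)2CHOH before the C15 alkoxide can be expelled, the closest known reactions being photoredox decarboxylative Giese macrocyclisations and intermolecular electroreductive Giese additions of N-hydroxyphthalimide esters, neither shown for a ten-membered carbocycle. The carbocycle C1–C10 closes in the 10-endo-trig mode through the new C5–C6 bond. C6 is controlled by the adjacent C7 stereocentre: the planar lactone radical should bond on the face opposite the C7–C8 branch, which also lets the chain take up the germacrane-like trans ring fusion. C4 is set by protonation of the cyclic enolate on its outer face and, being α to the ketone, can be equilibrated to the more stable epimer. The step needs chemoselectivity for the enone over the 1(10) olefin (5-exo or 6-endo closure) and over intermolecular addition: the electron-rich trisubstituted olefin is polarity-mismatched with the nucleophilic radical and offers only a fully substituted or a substituted carbon, the second acceptor of the target is absent because C13 is an amine and C8 a silyl ether, and slow addition at high dilution suppresses oligomers. The sacrificial Mg anode keeps the amine and the PMB ether from anodic oxidation.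

Step 19
Reactants: 27 (4S,6R,7S,8R,11R)-8-(TBSO)-13-(dimethylamino)-15-(PMBO)-3-oxogermacr-1(10)E-en-6,12-olide
Product: 28 (4S,6R,7R,8R,11R)-13-(dimethylamino)-8-hydroxy-15-(PMBO)-3-oxogermacr-1(10)E-en-6,12-olide
Conditions: HF·pyridine, pyridine, THF, 0 °C to rt
Reagents that add atoms: none
Why: HF·pyridine desilylation should free the 8-hydroxyl under mildly acidic conditions that spare the β,γ-unsaturated ketone, the Mannich base and the PMB ether.

Step 20
Reactants: 28 (4S,6R,7R,8R,11R)-13-(dimethylamino)-8-hydroxy-15-(PMBO)-3-oxogermacr-1(10)E-en-6,12-olide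
Product: 29 (4S,6R,7S,8R,11R)-8-(AngO)-13-(dimethylamino)-15-(PMBO)-3-oxogermacr-1(10)E-en-6,12-olide
Conditions: angelic acid, 2,4,6-trichlorobenzoyl chloride, Et3N, toluene, rt; then 28, 75 °C
Reagents that add atoms: angelic acid, C/C=C(/C)C(=O)O
Why: Yamaguchi-type esterification through the 2,4,6-trichlorobenzoic mixed anhydride should acylate the hindered 8-hydroxyl without a nucleophilic catalyst, which is what keeps the Z olefin of the angelate from isomerising to the tiglate.

Step 21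
Reactants: 29 (4S,6R,7S,8R,11R)-8-(AngO)-13-(dimethylamino)-15-(PMBO)-3-oxogermacr-1(10)E-en-6,12-olide
Product: 32 (1R,4S,6R,7S,8R,10R)-8-(AngO)-1,10-epoxy-15-(PMBO)-3-oxogermacr-11(13)-en-6,12-olide, via amine N-oxide 30 (not isolated), via epoxy amine N-oxide 31 (not isolated)
Conditions: mCPBA (2.2 equiv), CH2Cl2, −20 to 0 °C; then rt
Reagents that add atoms: 3-chloroperoxybenzoic acid, OOC(=O)c1cccc(Cl)c1
Why: The peracid should first oxidise the amine to its N-oxide and epoxidise the electron-rich 1(10) olefin (Prilezhaev reaction, stereospecific so the E geometry gives the trans epoxide, with attack on the outer face of the olefin in the ten-membered ring expected to give 1R,10R as in 1(10)-epoxidations of related germacranolides), and on warming the N-oxide should undergo Cope elimination across C11–C13 to give the α-methylene lactone.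

Step 22
Reactants: 32 (1R,4S,6R,7S,8R,10R)-8-(AngO)-1,10-epoxy-15-(PMBO)-3-oxogermacr-11(13)-en-6,12-olide
Product: 33 argophyllone B, (1R,4S,6R,7S,8R,10R)-8-(AngO)-1,10-epoxy-15-hydroxy-3-oxogermacr-11(13)-en-6,12-olide
Conditions: DDQ, CH2Cl2/pH 7 phosphate buffer (10:1), 0 °C to rt
Reagents that add atoms: none
Why: Oxidative PMB cleavage with DDQ at neutral pH should free the C15 hydroxyl and is kept for last because DDQ would oxidise the tertiary amine that is carried until step 21.

**Compound list**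

1 | 4-methylpent-3-en-1-ol | CC(C)=CCCO | starting material
2 | tert-butyldimethyl(4-methylpent-3-enyloxy)silane | CC(C)=CCCO[Si](C)(C)C(C)(C)C | intermediate
3 | (E)-5-(TBSO)-2-methylpent-2-en-1-ol | OC/C(C)=C/CCO[Si](C)(C)C(C)(C)C | intermediate
4 | (E)-1-bromo-5-(TBSO)-2-methylpent-2-ene | BrC/C(C)=C/CCO[Si](C)(C)C(C)(C)C | intermediate
5 | 1,3-dithiane | C1CSCSC1 | starting material
6 | 2-lithio-1,3-dithiane | [Li]C1SCCCS1 | intermediate
7 | 2-[(E)-5-(TBSO)-2-methylpent-2-enyl]-1,3-dithiane | CC(C)(C)[Si](C)(C)OCC/C=C(C)/CC1SCCCS1 | intermediate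
8 | (S)-5-(hydroxymethyl)furan-2(5H)-one | OC[C@H]1OC(=O)C=C1 | starting material
9 | (S)-5-(TBDPSOCH2)furan-2(5H)-one | CC(C)(C)[Si](OC[C@H]1OC(=O)C=C1)(c1ccccc1)c1ccccc1 | intermediate
10 | 2-lithio-2-[(E)-5-(TBSO)-2-methylpent-2-enyl]-1,3-dithiane | CC(C)(C)[Si](C)(C)OCC/C=C(C)/CC1([Li])SCCCS1 | intermediate
11 | lithium enolate of 12 (O-lithio 4,5-dihydrofuran-2-olate; 4,5-trans) | CC(C)(C)[Si](C)(C)OCC/C=C(C)/CC1(SCCCS1)[C@H]2C=C(O[Li])O[C@@H]2CO[Si](c3ccccc3)(c4ccccc4)C(C)(C)C | intermediate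
12 | (4S,5S)-5-(TBDPSOCH2)-4-{2-[(E)-5-(TBSO)-2-methylpent-2-enyl]-1,3-dithian-2-yl}dihydrofuran-2(3H)-one | CC(C)(C)[Si](C)(C)OCC/C=C(C)/CC1(SCCCS1)[C@H]2CC(=O)O[C@@H]2CO[Si](c3ccccc3)(c4ccccc4)C(C)(C)C | intermediate
13 | (4S,5S)-5-(TBDPSOCH2)-4-[(E)-6-(TBSO)-3-methylhex-3-enoyl]dihydrofuran-2(3H)-one | CC(C)(C)[Si](C)(C)OCC/C=C(C)/CC(=O)[C@H]1CC(=O)O[C@@H]1CO[Si](c2ccccc2)(c3ccccc3)C(C)(C)C | intermediate
14 | (4R,5S)-5-(TBDPSOCH2)-4-[(1R,3E)-6-(TBSO)-1-hydroxy-3-methylhex-3-enyl]dihydrofuran-2(3H)-one | CC(C)(C)[Si](C)(C)OCC/C=C(C)/C[C@@H](O)[C@H]1CC(=O)O[C@@H]1CO[Si](c2ccccc2)(c3ccccc3)C(C)(C)C | intermediate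
15 | (4S,5S)-4-[(1R,3E)-1,6-bis(TBSO)-3-methylhex-3-enyl]-5-(TBDPSOCH2)dihydrofuran-2(3H)-one | CC(C)(C)[Si](C)(C)OCC/C=C(C)/C[C@@H](O[Si](C)(C)C(C)(C)C)[C@H]1CC(=O)O[C@@H]1CO[Si](c2ccccc2)(c3ccccc3)C(C)(C)C | intermediate
16 | lithium enolate of 15 (O-lithio 4,5-dihydrofuran-2-olate) | CC(C)(C)[Si](C)(C)OCC/C=C(C)/C[C@@H](O[Si](C)(C)C(C)(C)C)[C@H]1C=C(O[Li])O[C@@H]1CO[Si](c2ccccc2)(c3ccccc3)C(C)(C)C | intermediate
17 | (3R,4S,5S)-4-[(1R,3E)-1,6-bis(TBSO)-3-methylhex-3-enyl]-5-(TBDPSOCH2)-3-(Me2NCH2)dihydrofuran-2(3H)-one | CC(C)(C)[Si](C)(C)OCC/C=C(C)/C[C@@H](O[Si](C)(C)C(C)(C)C)[C@H]1[C@H](CN(C)C)C(=O)O[C@@H]1CO[Si](c2ccccc2)(c3ccccc3)C(C)(C)C | intermediate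
18 | (3R,4S,5S)-4-[(1R,3E)-1-(TBSO)-6-hydroxy-3-methylhex-3-enyl]-5-(TBDPSOCH2)-3-(Me2NCH2)dihydrofuran-2(3H)-one | OCC/C=C(C)/C[C@@H](O[Si](C)(C)C(C)(C)C)[C@H]1[C@H](CN(C)C)C(=O)O[C@@H]1CO[Si](c2ccccc2)(c3ccccc3)C(C)(C)C | intermediate
19 | (3R,4S,5S)-4-[(1R,3E)-1-(TBSO)-3-methyl-6-oxohex-3-enyl]-5-(TBDPSOCH2)-3-(Me2NCH2)dihydrofuran-2(3H)-one | O=CC/C=C(C)/C[C@@H](O[Si](C)(C)C(C)(C)C)[C@H]1[C@H](CN(C)C)C(=O)O[C@@H]1CO[Si](c2ccccc2)(c3ccccc3)C(C)(C)C | intermediate
20 | 2-bromoprop-2-en-1-ol | OCC(Br)=C | starting material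
21 | 1-[(2-bromoprop-2-enyloxy)methyl]-4-methoxybenzene | C=C(Br)COCc1ccc(OC)cc1 | intermediate
22 | (3R,4S,5S)-4-[(1R,3E)-1-(TBSO)-6-hydroxy-3-methyl-7-(PMBOCH2)octa-3,7-dienyl]-5-(TBDPSOCH2)-3-(Me2NCH2)dihydrofuran-2(3H)-one (both carbinol epimers) | C=C(COCc1ccc(OC)cc1)C(O)C/C=C(C)/C[C@@H](O[Si](C)(C)C(C)(C)C)[C@H]2[C@H](CN(C)C)C(=O)O[C@@H]2CO[Si](c3ccccc3)(c4ccccc4)C(C)(C)C | intermediate
23 | (3R,4S,5S)-4-[(1R,3E)-1-(TBSO)-6-hydroxy-3-methyl-7-(PMBOCH2)octa-3,7-dienyl]-5-(hydroxymethyl)-3-(Me2NCH2)dihydrofuran-2(3H)-one (both carbinol epimers) | C=C(COCc1ccc(OC)cc1)C(O)C/C=C(C)/C[C@@H](O[Si](C)(C)C(C)(C)C)[C@H]2[C@H](CN(C)C)C(=O)O[C@@H]2CO | intermediate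
24 | (2S,3S,4R)-3-[(1R,3E)-1-(TBSO)-3-methyl-6-oxo-7-(PMBOCH2)octa-3,7-dienyl]-4-(Me2NCH2)-5-oxotetrahydrofuran-2-carbaldehyde | C=C(COCc1ccc(OC)cc1)C(=O)C/C=C(C)/C[C@@H](O[Si](C)(C)C(C)(C)C)[C@H]2[C@H](CN(C)C)C(=O)O[C@@H]2C=O | intermediate
25 | (2S,3S,4R)-3-[(1R,3E)-1-(TBSO)-3-methyl-6-oxo-7-(PMBOCH2)octa-3,7-dienyl]-4-(Me2NCH2)-5-oxotetrahydrofuran-2-carboxylic acid | C=C(COCc1ccc(OC)cc1)C(=O)C/C=C(C)/C[C@@H](O[Si](C)(C)C(C)(C)C)[C@H]2[C@H](CN(C)C)C(=O)O[C@@H]2C(=O)O | intermediate
26 | 1,3-dioxoisoindolin-2-yl ester of 25 (N-acyloxyphthalimide) | C=C(COCc1ccc(OC)cc1)C(=O)C/C=C(C)/C[C@@H](O[Si](C)(C)C(C)(C)C)[C@H]2[C@H](CN(C)C)C(=O)O[C@@H]2C(=O)ON3C(=O)c4ccccc4C3=O | intermediate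
27 | (4S,6R,7S,8R,11R)-8-(TBSO)-13-(dimethylamino)-15-(PMBO)-3-oxogermacr-1(10)E-en-6,12-olide | CN(C)C[C@@H]1C(=O)O[C@@H]2C[C@@H](COCc3ccc(OC)cc3)C(=O)C/C=C(C)/C[C@@H](O[Si](C)(C)C(C)(C)C)[C@@H]12 | intermediate
28 | (4S,6R,7R,8R,11R)-13-(dimethylamino)-8-hydroxy-15-(PMBO)-3-oxogermacr-1(10)E-en-6,12-olide | CN(C)C[C@@H]1C(=O)O[C@@H]2C[C@@H](COCc3ccc(OC)cc3)C(=O)C/C=C(C)/C[C@@H](O)[C@@H]12 | intermediate
29 | (4S,6R,7S,8R,11R)-8-(AngO)-13-(dimethylamino)-15-(PMBO)-3-oxogermacr-1(10)E-en-6,12-olide | CN(C)C[C@@H]1C(=O)O[C@@H]2C[C@@H](COCc3ccc(OC)cc3)C(=O)C/C=C(C)/C[C@@H](OC(=O)/C(C)=C\C)[C@@H]12 | intermediate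
30 | N-oxide of 29 | C[N+](C)([O-])C[C@@H]1C(=O)O[C@@H]2C[C@@H](COCc3ccc(OC)cc3)C(=O)C/C=C(C)/C[C@@H](OC(=O)/C(C)=C\C)[C@@H]12 | intermediate
31 | (1R,10R)-1,10-epoxide of N-oxide 30 | C[N+](C)([O-])C[C@@H]1C(=O)O[C@@H]2C[C@@H](COCc3ccc(OC)cc3)C(=O)C[C@H]4O[C@]4(C)C[C@@H](OC(=O)/C(C)=C\C)[C@@H]12 | intermediate
32 | (1R,4S,6R,7S,8R,10R)-8-(AngO)-1,10-epoxy-15-(PMBO)-3-oxogermacr-11(13)-en-6,12-olide | C=C1C(=O)O[C@@H]2C[C@@H](COCc3ccc(OC)cc3)C(=O)C[C@H]4O[C@]4(C)C[C@@H](OC(=O)/C(C)=C\C)[C@@H]12 | intermediate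
33 | argophyllone B, (1R,4S,6R,7S,8R,10R)-8-(AngO)-1,10-epoxy-15-hydroxy-3-oxogermacr-11(13)-en-6,12-olide | C=C1C(=O)O[C@@H]2C[C@@H](CO)C(=O)C[C@H]3O[C@]3(C)C[C@@H](OC(=O)/C(C)=C\C)[C@@H]12 | target

**Step count and risks**

Total steps: 22. Longest linear sequence: 20 steps (1–4, 6–12, 14–22, from 4-methylpent-3-en-1-ol).

Steps most likely to fail:

1. Step 18 (key step). The C6 radical may be consumed before it closes the strained ten-membered ring, by further reduction and protonation, by hydrogen abstraction from the medium, by 5-exo or 6-endo attack on the 1(10) olefin, or by intermolecular addition. Bond formation on the face syn to the C7 branch would give the cis-lactone, and slow protonation would let the enolate expel the C15 alkoxide. Fallback (ring-closing metathesis in place of the radical closure): the Dess–Martin stage of step 16 is stopped at keto aldehyde 24. This is methylenated chemoselectively at the aldehyde with CH2I2, Zn and Ti(O-i-Pr)4 (Takai conditions, which leave the enone ketone alone and do not epimerise C6) to give the C6-ethenyl dienone F1. Ring-closing metathesis of its camphorsulfonate salt with the second-generation Hoveyda–Grubbs catalyst in toluene at high dilution joins the C6 vinyl group to the enone methylene carbon with loss of ethylene and should give the ten-membered 4-en-3-one F2. In F2, C5 is the former aldehyde carbon and C6 keeps the configuration set in step 6. Conjugate reduction with [(Ph3P)CuH]6 then gives 27, where the route is rejoined.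

2. Step 21. The peracid may deliver oxygen to the other face of the 1(10) olefin of the flexible 3-oxo ring, the acid formed may open the trisubstituted epoxide, or the N-oxide may eliminate incompletely. Fallback (reagent-controlled epoxidation after a separate unmasking): 29 is quaternised with MeI to the trimethylammonium iodide F3, which loses trimethylamine on treatment with aqueous NaHCO3 to give the α-methylene lactone F4. Shi epoxidation of F4 with the D-fructose-derived ketone 1,2:4,5-di-O-isopropylidene-β-D-erythro-2,3-hexodiulo-2,6-pyranose and KHSO5 (K2CO3 buffer, MeCN/dimethoxymethane/H2O, 0 °C) should epoxidise only the electron-rich trisubstituted olefin and, through its spiro transition state, give the 1R,10R epoxide 32, where the route is rejoined.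

3. Step 6. The basic lithiodithiane may deprotonate the butenolide at C6 (loss of the stereocentre through the furanolate) or add 1,2 to the carbonyl, and the product enolate may add to a second butenolide. Fallback (radical in place of carbanion conjugate addition): 7 is lithiated as in step 6 and carboxylated with CO2 to the dithiane-2-carboxylic acid F5. Photoredox decarboxylation ([Ir(dF(CF3)ppy)2(dtbbpy)]PF6, K2HPO4, DMSO, blue light) in the presence of butenolide 9 generates the neutral 2-dithianyl radical. This should add to C7 anti to the C6 substituent (decarboxylative Giese addition) and, after reduction and protonation, give 12, where the route is rejoined.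

**Further compounds**

F1 | step 18 | C6-ethenyl analogue of 24 (CH=CH2 in place of CHO) | C=C(COCc1ccc(OC)cc1)C(=O)C/C=C(C)/C[C@@H](O[Si](C)(C)C(C)(C)C)[C@H]2[C@H](CN(C)C)C(=O)O[C@@H]2C=C
F2 | step 18 | 4,5-didehydro analogue of 27 (ring C4=C5 enone, olefin geometry as formed) | CN(C)C[C@@H]1C(=O)O[C@@H]2C=C(COCc3ccc(OC)cc3)C(=O)C/C=C(C)/C[C@@H](O[Si](C)(C)C(C)(C)C)[C@@H]12
F3 | step 21 | 13-trimethylammonium iodide derived from 29 | C[N+](C)(C)C[C@@H]1C(=O)O[C@@H]2C[C@@H](COCc3ccc(OC)cc3)C(=O)C/C=C(C)/C[C@@H](OC(=O)/C(C)=C\C)[C@@H]12.[I-]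
F4 | step 21 | (4S,6R,7S,8R)-8-(AngO)-15-(PMBO)-3-oxogermacra-1(10)E,11(13)-dien-6,12-olide | C=C1C(=O)O[C@@H]2C[C@@H](COCc3ccc(OC)cc3)C(=O)C/C=C(C)/C[C@@H](OC(=O)/C(C)=C\C)[C@@H]12
F5 | step 6 | 2-[(E)-5-(TBSO)-2-methylpent-2-enyl]-1,3-dithiane-2-carboxylic acid | CC(C)(C)[Si](C)(C)OCC/C=C(C)/CC1(C(=O)O)SCCCS1
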